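**Assumption:** the SMILES is read as (1S,2S), meaning the C1 aryl and C2 aroyl groups are cis, with the fused-ring methoxy at C8 (peri to C1). The route targets exactly this isomer.

## Retrosynthetic overview

1. Target ⇐ its hexaacetate by lipase deacetylation at neutral pH. The C3=C4 bond ⇐ intramolecular aldol condensation of a 1,4-diketone CH2 onto a ring-B aldehyde, so the carbocycle is closed last.
2. 1,4-Diketone ⇐ bis-Weinreb amide + 2 ArMgBr. The bis-amide ⇐ Me3Al/MeNHOMe opening of a trans-3,4-disubstituted chroman-2-one, whose ring oxygen becomes the 8-OMe.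
3. C2 ⇐ anti alkylation of the lactone enolate. The 3,4-trans lactone corresponds to the 1,2-cis target once the lactone C=O becomes the C2 aroyl group.
4. C1 ⇐ Rh/(S)-SEGPHOS 1,4-addition of the ring-A boronic acid to a daphnetin-derived coumarin.
5. Ring order: both benzene rings are bought; the coumarin pyranone ring serves as a stereochemical template and is opened; the dihydronaphthalene ring is formed last.

## Forward route

**Step 1**
Reactants: 1, 2,3,4-trihydroxybenzaldehyde
Product: 2, 3,4-bis(benzyloxy)-2-hydroxybenzaldehyde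
Conditions: BnBr (2.1 equiv), K2CO3, DMF, rt
Reagents that add atoms: benzyl bromide, BrCc1ccccc1
Why: Williamson etherification; the 2-OH is hydrogen-bonded to the aldehyde and least nucleophilic, so two equivalents go to O3 and O4.

**Step 2**
Reactants: 2
Product: 3, 3,4-bis(benzyloxy)-2-methoxybenzaldehyde
Conditions: MeI, K2CO3, DMF, 40 °C
Reagents that add atoms: iodomethane, CI
Why: Williamson O-methylation of the remaining chelated phenol.

**Step 3**
Reactants: 3
Product: 4, 3,4-bis(benzyloxy)-2-methoxyphenol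
Conditions: mCPBA, CH2Cl2, rt; then K2CO3, MeOH
Reagents that add atoms: mCPBA, OOC(=O)c1cccc(Cl)c1 (supplies the phenol O; the formyl carbon leaves as formate)
Why: Baeyer–Villiger (Dakin-type) oxidation; the electron-rich aryl migrates to give the aryl formate, which is methanolysed.

**Step 4**
Reactants: 4
Product: 5, 3,4-bis(benzyloxy)-2-methoxyphenyl triflate
Conditions: Tf2O, pyridine, CH2Cl2, 0 °C
Reagents that add atoms: triflic anhydride, O=S(=O)(OS(=O)(=O)C(F)(F)F)C(F)(F)F
Why: O-sulfonylation of the phenol gives a cross-coupling handle.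

**Step 5**
Reactants: 5
Product: 6, 2-[3,4-bis(benzyloxy)-2-methoxyphenyl]-4,4,5,5-tetramethyl-1,3,2-dioxaborolane
Conditions: B2pin2, PdCl2(dppf), KOAc, dioxane, 85 °C
Reagents that add atoms: bis(pinacolato)diboron, CC1(C)OB(OC1(C)C)B1OC(C)(C)C(C)(C)O1
Why: Miyaura borylation of the aryl triflate.

**Step 6**
Reactants: 6
Product: 7, [3,4-bis(benzyloxy)-2-methoxyphenyl]boronic acid
Conditions: NaIO4, NH4OAc, acetone/H2O, rt
Reagents that add atoms: water, O
Why: periodate cleaves the pinacol, releasing the free boronic acid needed for base-free Rh transmetalation.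

**Step 7**
Reactants: 8, daphnetin (7,8-dihydroxycoumarin)
Product: 9, 7-(benzyloxy)-8-hydroxy-2H-chromen-2-one
Conditions: BnBr (1.05 equiv), K2CO3 (1.1 equiv), DMF, 0 °C to rt
Reagents that add atoms: benzyl bromide, BrCc1ccccc1
Why: the 7-OH is a vinylogous acid (conjugated to the lactone C=O) and far more acidic than the 8-OH, so monoalkylation is O7-selective (Williamson).

**Step 8**
Reactants: 9; 7
Product: 10, (4S)-7-(benzyloxy)-4-[3,4-bis(benzyloxy)-2-methoxyphenyl]-8-hydroxychroman-2-one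
Conditions: Rh(acac)(C2H4)2 (3 mol %), (S)-SEGPHOS, 7 (3 equiv), dioxane/H2O 10:1, 60 °C
Reagents that add atoms: boronic acid 7, COc1c(B(O)O)ccc(OCc2ccccc2)c1OCc1ccccc1 (transfers the aryl group)
Why: Hayashi–Miyaura asymmetric 1,4-addition; the aryl–Rh(SEGPHOS) species adds to one face of the coumarin C3=C4 bond and sets C4 (future C1) as S. The (R)-ligand is known to give (R)-4-arylchroman-2-ones, so the (S)-ligand is used. This is the first stereocentre.

**Step 9**
Reactants: 10
Product: 11, (4S)-7-(benzyloxy)-4-[3,4-bis(benzyloxy)-2-methoxyphenyl]-5-bromo-8-hydroxychroman-2-one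
Conditions: NBS (1.0 equiv), MeCN, −30 °C
Reagents that add atoms: N-bromosuccinimide, O=C1CCC(=O)N1Br
Why: electrophilic aromatic bromination para to the only free phenol (both ortho positions are blocked); the ether-only ring A reacts much more slowly at low temperature. C5 is the future C4a.

**Step 10**
Reactants: 11
Product: 12, (4S)-7,8-bis(benzyloxy)-4-[3,4-bis(benzyloxy)-2-methoxyphenyl]-5-bromochroman-2-one
Conditions: BnBr, K2CO3, DMF, rt
Reagents that add atoms: benzyl bromide, BrCc1ccccc1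
Why: Williamson protection of the phenol before enolate chemistry.

**Step 11**
Reactants: 12; 13, 2-bromo-N-methoxy-N-methylacetamide
Product: 14, 2-[(3R,4S)-7,8-bis(benzyloxy)-4-[3,4-bis(benzyloxy)-2-methoxyphenyl]-5-bromo-2-oxochroman-3-yl]-N-methoxy-N-methylacetamide (3,4-trans)
Conditions: LiHMDS, THF, −78 °C; then 13, −78 to −40 °C
Reagents that add atoms: 13, CON(C)C(=O)CBr
Why: lactone enolate alkylation; the C4 aryl is pseudo-axial (reinforced by the peri bromine) and the electrophile enters anti to it, giving the 3,4-trans lactone. This sets C2 with the relative configuration that becomes 1,2-cis in the carbocycle.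

**Step 12**
Reactants: 14
Product: 15, (2R)-2-{(S)-[3,4-bis(benzyloxy)-2-methoxyphenyl][3,4-bis(benzyloxy)-6-bromo-2-hydroxyphenyl]methyl}-N1,N4-dimethoxy-N1,N4-dimethylbutanediamide
Conditions: Me3Al, MeNH(OMe)·HCl, CH2Cl2, 0 °C to rt
Reagents that add atoms: N,O-dimethylhydroxylamine hydrochloride, CNOC.Cl
Why: Weinreb aminolysis of the activated aryl lactone gives the second Weinreb amide and frees the phenol without touching either stereocentre.

**Step 13**
Reactants: 15
Product: 16, (2R)-2-{(S)-[3,4-bis(benzyloxy)-2-methoxyphenyl][3,4-bis(benzyloxy)-6-bromo-2-methoxyphenyl]methyl}-N1,N4-dimethoxy-N1,N4-dimethylbutanediamide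
Conditions: MeI, K2CO3, DMF, rt (telescoped from step 12)
Reagents that add atoms: iodomethane, CI
Why: Williamson O-methylation installs the 8-OMe; carbonate cannot deprotonate the amide α-CH, so C2 is unaffected.

**Step 14**
Reactants: 16; 17, 4-(benzyloxy)phenylmagnesium bromide
Product: 18, (2R)-2-{(S)-[3,4-bis(benzyloxy)-2-methoxyphenyl][3,4-bis(benzyloxy)-6-bromo-2-methoxyphenyl]methyl}-1,4-bis[4-(benzyloxy)phenyl]butane-1,4-dione
Conditions: 17 (5 equiv), THF, 0 °C to rt; cold sat. NH4Cl quench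
Reagents that add atoms: 17, Br[Mg]c1ccc(OCc2ccccc2)cc1
Why: double Weinreb ketone synthesis; the chelated tetrahedral intermediates stop at the ketone stage, and the α-stereocentre only becomes α-keto on the cold quench.

**Step 15**
Reactants: 18
Product: 19, (2R)-2-[(S)-(6-bromo-3,4-dihydroxy-2-methoxyphenyl)(3,4-dihydroxy-2-methoxyphenyl)methyl]-1,4-bis(4-hydroxyphenyl)butane-1,4-dione (used crude)
Conditions: BCl3, pentamethylbenzene, CH2Cl2, −78 °C; MeOH quench
Reagents that add atoms: none
Why: Lewis-acid debenzylation of the six aryl benzyl ethers with a non-basic cation scavenger; ketones, ArBr and ArOMe survive at −78 °C, and the step is done before the acid-sensitive enone exists.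

**Step 16**
Reactants: 19
Product: 20, the hexaacetate of 19
Conditions: Ac2O, pyridine, DMAP (cat.), CH2Cl2, 0 °C to rt
Reagents that add atoms: acetic anhydride, CC(=O)OC(C)=O
Why: O-acetylation; the acetates tolerate Pd, periodate and boron aldol chemistry and can later be removed at neutral pH.

**Step 17**
Reactants: 20
Product: 21, (2R)-2-[(S)-(3,4-diacetoxy-6-ethenyl-2-methoxyphenyl)(3,4-diacetoxy-2-methoxyphenyl)methyl]-1,4-bis(4-acetoxyphenyl)butane-1,4-dione
Conditions: Bu3SnCH=CH2, Pd(PPh3)4 (10 mol %), toluene, 100 °C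
Reagents that add atoms: tributyl(vinyl)stannane, C=C[Sn](CCCC)(CCCC)CCCC
Why: Stille coupling under neutral, base-free conditions, so the aryl acetates and the α-keto stereocentre survive.

**Step 18**
Reactants: 21
Product: 22, (2R)-2-[(S)-(3,4-diacetoxy-6-formyl-2-methoxyphenyl)(3,4-diacetoxy-2-methoxyphenyl)methyl]-1,4-bis(4-acetoxyphenyl)butane-1,4-dione
Conditions: OsO4 (cat.), NaIO4, 2,6-lutidine, dioxane/H2O, rt
Reagents that add atoms: osmium tetroxide, O=[Os](=O)(=O)=O; sodium periodate, [Na+].[O-]I(=O)(=O)=O (source of the aldehyde O)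
Why: Lemieux–Johnson oxidative cleavage of the styrene gives the ring-B aldehyde (future C4).

**Step 19**
Reactants: 22
Product: 23, [(1S,2S)-6,7-diacetoxy-1-(3,4-diacetoxy-2-methoxyphenyl)-4-hydroxy-8-methoxy-1,2,3,4-tetrahydronaphthalene-2,3-diyl]bis[(4-acetoxyphenyl)methanone], mixture at C3/C4
Conditions: n-Bu2BOTf (1.2 equiv), i-Pr2NEt (1.3 equiv), CH2Cl2, −78 °C; pH 7 buffer
Reagents that add atoms: none
Why: boron-mediated intramolecular aldol; soft enolisation occurs at the unhindered CH2 ketone (the other ketone could only enolise toward the tertiary C2–H), and the enolate closes the six-membered ring onto the aldehyde, leaving C1 and C2 untouched.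

**Step 20**
Reactants: 23
Product: 24, [(1S,2S)-6,7-diacetoxy-1-(3,4-diacetoxy-2-methoxyphenyl)-8-methoxy-1,2-dihydronaphthalene-2,3-diyl]bis[(4-acetoxyphenyl)methanone]
Conditions: Martin sulfurane, CH2Cl2, 0 °C to rt
Reagents that add atoms: none
Why: neutral dehydration of the benzylic β-hydroxy ketone to the conjugated enone; no base strong enough to epimerise the now more acidic C2–H is present.

**Step 21**
Reactants: 24
Product: 25, [(1S,2S)-1-(3,4-dihydroxy-2-methoxyphenyl)-6,7-dihydroxy-8-methoxy-1,2-dihydronaphthalene-2,3-diyl]bis[(4-hydroxyphenyl)methanone]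
Conditions: lipase (Candida antarctica lipase B, immobilised), n-BuOH (excess), THF/MTBE, 40 °C, N2
Reagents that add atoms: none (acetyl groups are transferred to n-BuOH)
Why: lipase (serine hydrolase) transesterification of the six activated aryl acetates at neutral pH; this unmasks the catechols without enolising C2 (which would give the trans isomer) and without base-induced catechol oxidation.

## Compound list

1 | 2,3,4-trihydroxybenzaldehyde | O=Cc1ccc(O)c(O)c1O | starting material
2 | 3,4-bis(benzyloxy)-2-hydroxybenzaldehyde | O=Cc1ccc(OCc2ccccc2)c(OCc2ccccc2)c1O | intermediate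
3 | 3,4-bis(benzyloxy)-2-methoxybenzaldehyde | COc1c(C=O)ccc(OCc2ccccc2)c1OCc1ccccc1 | intermediate
4 | 3,4-bis(benzyloxy)-2-methoxyphenol | COc1c(O)ccc(OCc2ccccc2)c1OCc1ccccc1 | intermediate
5 | 3,4-bis(benzyloxy)-2-methoxyphenyl triflate | COc1c(OS(=O)(=O)C(F)(F)F)ccc(OCc2ccccc2)c1OCc1ccccc1 | intermediate
6 | aryl pinacol boronate | COc1c(B2OC(C)(C)C(C)(C)O2)ccc(OCc2ccccc2)c1OCc1ccccc1 | intermediate
7 | [3,4-bis(benzyloxy)-2-methoxyphenyl]boronic acid | COc1c(B(O)O)ccc(OCc2ccccc2)c1OCc1ccccc1 | intermediate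
8 | daphnetin | O=C1C=Cc2ccc(O)c(O)c2O1 | starting material
9 | 7-(benzyloxy)-8-hydroxycoumarin | O=C1C=Cc2ccc(OCc3ccccc3)c(O)c2O1 | intermediate
10 | (4S)-4-aryl-7-(benzyloxy)-8-hydroxychroman-2-one | COc1c([C@@H]2CC(=O)Oc3c(O)c(OCc4ccccc4)ccc32)ccc(OCc2ccccc2)c1OCc1ccccc1 | intermediate
11 | (4S)-5-bromo-8-hydroxy chromanone | COc1c([C@@H]2CC(=O)Oc3c(O)c(OCc4ccccc4)cc(Br)c32)ccc(OCc2ccccc2)c1OCc1ccccc1 | intermediate
12 | (4S)-7,8-bis(benzyloxy)-5-bromo chromanone | COc1c([C@@H]2CC(=O)Oc3c(OCc4ccccc4)c(OCc4ccccc4)cc(Br)c32)ccc(OCc2ccccc2)c1OCc1ccccc1 | intermediate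
13 | 2-bromo-N-methoxy-N-methylacetamide | CON(C)C(=O)CBr | starting material
14 | (3R,4S)-trans-3-(Weinreb-amidomethyl) chromanone | COc1c([C@@H]2[C@@H](CC(=O)N(C)OC)C(=O)Oc3c(OCc4ccccc4)c(OCc4ccccc4)cc(Br)c32)ccc(OCc2ccccc2)c1OCc1ccccc1 | intermediate
15 | bis-Weinreb amide, free phenol | COc1c([C@H]([C@@H](CC(=O)N(C)OC)C(=O)N(C)OC)c2c(O)c(OCc3ccccc3)c(OCc3ccccc3)cc2Br)ccc(OCc2ccccc2)c1OCc1ccccc1 | intermediate
16 | bis-Weinreb amide, methyl ether | COc1c([C@H]([C@@H](CC(=O)N(C)OC)C(=O)N(C)OC)c2c(OC)c(OCc3ccccc3)c(OCc3ccccc3)cc2Br)ccc(OCc2ccccc2)c1OCc1ccccc1 | intermediate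
17 | 4-(benzyloxy)phenylmagnesium bromide | Br[Mg]c1ccc(OCc2ccccc2)cc1 | starting material
18 | hexabenzyl 1,4-diketone | COc1c([C@H]([C@@H](CC(=O)c2ccc(OCc3ccccc3)cc2)C(=O)c2ccc(OCc3ccccc3)cc2)c2c(OC)c(OCc3ccccc3)c(OCc3ccccc3)cc2Br)ccc(OCc2ccccc2)c1OCc1ccccc1 | intermediate
19 | hexaphenol bromo-diketone | COc1c([C@H]([C@@H](CC(=O)c2ccc(O)cc2)C(=O)c2ccc(O)cc2)c2c(OC)c(O)c(O)cc2Br)ccc(O)c1O | intermediate
20 | hexaacetate bromo-diketone | COc1c([C@H]([C@@H](CC(=O)c2ccc(OC(C)=O)cc2)C(=O)c2ccc(OC(C)=O)cc2)c2c(OC)c(OC(C)=O)c(OC(C)=O)cc2Br)ccc(OC(C)=O)c1OC(C)=O | intermediate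
21 | hexaacetate vinyl-diketone | COc1c([C@H]([C@@H](CC(=O)c2ccc(OC(C)=O)cc2)C(=O)c2ccc(OC(C)=O)cc2)c2c(OC)c(OC(C)=O)c(OC(C)=O)cc2C=C)ccc(OC(C)=O)c1OC(C)=O | intermediate
22 | hexaacetate formyl-diketone | COc1c([C@H]([C@@H](CC(=O)c2ccc(OC(C)=O)cc2)C(=O)c2ccc(OC(C)=O)cc2)c2c(OC)c(OC(C)=O)c(OC(C)=O)cc2C=O)ccc(OC(C)=O)c1OC(C)=O | intermediate
23 | aldol adduct (C3/C4 mixture) | COc1c([C@H]2c3c(cc(OC(C)=O)c(OC(C)=O)c3OC)C(O)C(C(=O)c3ccc(OC(C)=O)cc3)[C@H]2C(=O)c2ccc(OC(C)=O)cc2)ccc(OC(C)=O)c1OC(C)=O | intermediate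
24 | hexaacetate of the target | COc1c([C@H]2c3c(cc(OC(C)=O)c(OC(C)=O)c3OC)C=C(C(=O)c3ccc(OC(C)=O)cc3)[C@H]2C(=O)c2ccc(OC(C)=O)cc2)ccc(OC(C)=O)c1OC(C)=O | intermediate
25 | [(1S,2S)-1-(3,4-dihydroxy-2-methoxyphenyl)-6,7-dihydroxy-8-methoxy-1,2-dihydronaphthalene-2,3-diyl]bis[(4-hydroxyphenyl)methanone] | COc1c([C@H]2c3c(cc(O)c(O)c3OC)C=C(C(=O)c3ccc(O)cc3)[C@H]2C(=O)c2ccc(O)cc2)ccc(O)c1O | target

## Summary

Total steps: 21. Longest linear sequence: 20 (1 → 7, then 10 → 25; the daphnetin branch is 15).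

Steps most likely to fail, each with a fallback:

- **Step 8 (Rh 1,4-addition).** An ortho-methoxy, electron-rich boronic acid adding to an electron-rich coumarin risks protodeboronation and low conversion. Fallback: build the achiral 4-arylcoumarin (Suzuki coupling of 7 with the 4-triflyloxycoumarin) and set C1 by CuH/(S)-DTBM-SEGPHOS asymmetric conjugate reduction.
- **Step 9 (bromination).** Ring A may compete with ring B for NBS. Fallback: drop the halogen handle. Carry ring-B oxygens as MOM ethers, switch ring A and the aroyl groups to acetates (deactivating ring A), then close the carbocycle by acid-mediated intramolecular Friedel–Crafts cyclisation of a C3 aminomethylene ketone onto the free ring-B phenol.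
- **Steps 19–20 (aldol closure and dehydration).** Competing enolisation at C2 would erode the cis stereocentre. Fallback: close the ring on the hexabenzyl series under thermodynamic conditions, then reset C2 by kinetic protonation of the lithium dienolate (LiHMDS, −78 °C, hindered phenol) anti to the C1 aryl, and finish with BCl3/pentamethylbenzene debenzylation.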